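Everything rests on disconnecting both arenes themselves. In each benzene ring, the contiguous oxygen substituents on C3–C5 and the benzylic carbon on C1, opposite the central oxygen, map onto two pieces. One is a 2,3-dimethoxycyclobutenone (aryl C2–C5: one CH, two C–OMe, one C=O). The other is a 1,1-disubstituted vinyl unit (aryl C1, C6). In one operation a trans-(3R,4R)-butyrolactone with two 2-(tributylstannyl)allyl arms is cross-coupled twice with a squarate-derived 4-chlorocyclobutenone. Heating then turns both four-membered rings, via dienylketenes, into 3-hydroxy-4,5-dimethoxyphenyl rings. The stereocentres are set earlier by an auxiliary-controlled oxidative enolate dimerisation, and double O-methylation ends the route.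

Key step: step 12

Assumption: (−)-cubebininolide is taken as the (3R,4R)-trans lactone of the given SMILES. Aryl atoms are numbered from C1 (bearing the benzylic CH2) so that C5 is the carbon that first appears as the free phenol. The chlorocyclobutenone is used as the racemate because its stereocentre is lost.

Step 1
Reactants: 1 diethyl malonate; 2 2,3-dibromopropene
Product: 3 diethyl 2-(2-bromoprop-2-en-1-yl)malonate
Conditions: NaH (1.0 equiv), 1 (1.5 equiv), THF, 0 °C; then 2 (1.0 equiv), 0 °C to rt
Reagents that add atoms: none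
Why: Malonic ester alkylation (SN2), in which the soft sodium enolate displaces only the allylic bromide of 2, the vinylic bromide is inert, and the excess of 1 suppresses dialkylation.

Step 2
Reactants: 3 diethyl 2-(2-bromoprop-2-en-1-yl)malonate
Product: 5 4-bromopent-4-enoic acid, via 2-(2-bromoallyl)malonic acid 4 (not isolated)
Conditions: NaOH, EtOH/H2O, 50 °C; aq HCl to pH 1; crude 4 heated neat, 150 °C
Reagents that add atoms: sodium hydroxide, [Na+].[OH-]
Why: Saponification and thermal decarboxylation of the malonic acid through the usual cyclic transition state (malonic ester synthesis), under conditions too mild to dehydrobrominate the vinylic bromide.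

Step 3
Reactants: 5 4-bromopent-4-enoic acid; 6 (S)-4-isopropyloxazolidin-2-one
Product: 8 (S)-3-(4-bromopent-4-enoyl)-4-isopropyloxazolidin-2-one, via mixed pivalic anhydride 7 (not isolated)
Conditions: PivCl, Et3N, THF, −20 °C; then LiCl, 6, −20 °C to rt
Reagents that add atoms: none
Why: Mixed-anhydride N-acylation of an oxazolidinone, in which LiCl/Et3N activates 6 without strong base and attack occurs at the less hindered acyl group of 7, leaving the auxiliary stereocentre untouched.

Step 4
Reactants: 8 (S)-3-(4-bromopent-4-enoyl)-4-isopropyloxazolidin-2-one (two molecules)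
Product: 10 (2R,3R)-2,3-bis(2-bromoallyl)-1,4-bis[(4S)-4-isopropyl-2-oxooxazolidin-3-yl]butane-1,4-dione, via lithium Z-enolate 9 (not isolated)
Conditions: LiN(iPr)2 (1.1 equiv), THF, −78 °C; TiCl4 (1.1 equiv), −78 to 0 °C; separation of the minor diastereomers
Reagents that add atoms: none
Why: Oxidative homocoupling of a chiral imide enolate, in which tetravalent titanium takes one electron from each chelated enolate 9 and the two α-carbons join on the faces remote from the isopropyl groups, the same facial sense as an Evans alkylation, which should set both new stereocentres as R.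

Step 5
Reactants: 10 (2R,3R)-2,3-bis(2-bromoallyl)-1,4-bis[(4S)-4-isopropyl-2-oxooxazolidin-3-yl]butane-1,4-dione
Product: 11 (2R,3R)-2,3-bis(2-bromoallyl)butane-1,4-diol
Conditions: LiBH4 (6 equiv), MeOH (6 equiv), THF, 0 °C to rt
Reagents that add atoms: none
Why: Reductive auxiliary removal with borohydride, which takes both acyl groups (and any lactone formed when the first alkoxide attacks the second imide) to primary alcohols without enolisation, so the stereocentres persist and the vinylic bromides survive.

Step 6
Reactants: 11 (2R,3R)-2,3-bis(2-bromoallyl)butane-1,4-diol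
Product: 12 (2R,3R)-2,3-bis(2-bromoallyl)-1,4-bis(tert-butyldimethylsilyloxy)butane
Conditions: TBSCl (2.5 equiv), imidazole (5 equiv), DMF, rt
Reagents that add atoms: tert-butyldimethylsilyl chloride, CC(C)(C)[Si](C)(C)Cl
Why: Standard silyl ether formation on two primary alcohols, which removes the acidic protons and gives a soluble substrate for the organolithium step.

Step 7
Reactants: 12 (2R,3R)-2,3-bis(2-bromoallyl)-1,4-bis(tert-butyldimethylsilyloxy)butane
Product: 14 (2R,3R)-1,4-bis(tert-butyldimethylsilyloxy)-2,3-bis[2-(tributylstannyl)allyl]butane, via bis(alkenyllithium) 13 (not isolated)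
Conditions: t-BuLi (4.4 equiv), Et2O, −78 °C; Bu3SnCl (2.5 equiv), −78 °C to rt; Et3N-washed silica
Reagents that add atoms: tributyltin chloride, CCCC[Sn](Cl)(CCCC)CCCC
Why: Bromine–lithium exchange and stannylation of the alkenyllithium put tin exactly where bromine was, and this palladium-free method is used before the lactone exists because a dibromide treated with zerovalent palladium and Bu3SnSnBu3 would pass through a bromide/stannane pair with 1,6-related sp2 carbons and close a six-membered ring (Stille–Kelly coupling), while a lactone would not survive t-BuLi.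

Step 8
Reactants: 14 (2R,3R)-1,4-bis(tert-butyldimethylsilyloxy)-2,3-bis[2-(tributylstannyl)allyl]butane
Product: 15 (2R,3R)-2,3-bis[2-(tributylstannyl)allyl]butane-1,4-diol
Conditions: Bu4NF (3 equiv), THF, 0 °C to rt
Reagents that add atoms: none
Why: Fluoride-induced desilylation cleaves the Si–O bonds under non-acidic conditions, so no protodestannylation should occur.

Step 9
Reactants: 15 (2R,3R)-2,3-bis[2-(tributylstannyl)allyl]butane-1,4-diol
Product: 18 (3R,4R)-3,4-bis[2-(tributylstannyl)allyl]dihydrofuran-2(3H)-one, via hydroxy aldehyde 16 (not isolated), via lactol 17 (not isolated)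
Conditions: Pr4N[RuO4] (10 mol %), NMO (4 equiv), 4 Å MS, CH2Cl2, rt
Reagents that add atoms: none
Why: Ley–Griffith oxidative lactonisation of a 1,4-diol, in which 16 closes to 17 and is oxidised again, the homotopic hydroxyl groups of C2-symmetric 15 give one and the same lactone, the neutral medium spares the alkenylstannanes, and the trans arrangement is both retained and the more stable one.

Step 10
Reactants: 19 dimethyl squarate
Product: 20 4-hydroxy-2,3-dimethoxycyclobut-2-en-1-one (racemic)
Conditions: LiAlH(OtBu)3 (1.1 equiv), THF, −78 to −20 °C; pH 7 buffer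
Reagents that add atoms: none
Why: Chemoselective 1,2-reduction of one squarate carbonyl by a bulky, mild hydride, after which the remaining vinylogous ester is too unreactive to be reduced again and the neutral quench avoids acid-induced loss of methanol.

Step 11
Reactants: 20 4-hydroxy-2,3-dimethoxycyclobut-2-en-1-one
Product: 21 4-chloro-2,3-dimethoxycyclobut-2-en-1-one (racemic)
Conditions: Me2C=C(Cl)NMe2 (1.1 equiv), CH2Cl2, 0 °C; concentrated cold and used at once
Reagents that add atoms: 1-chloro-N,N,2-trimethylprop-1-en-1-amine, CC(C)=C(Cl)N(C)C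
Why: Neutral deoxychlorination with an α-chloroenamine, in which the alcohol adds to the keteniminium form and chloride displaces the activated oxygen at C4 without release of HCl, leaving only an inert amide that need not be removed before the coupling.

Step 12
Reactants: 18 (3R,4R)-3,4-bis[2-(tributylstannyl)allyl]dihydrofuran-2(3H)-one; 21 4-chloro-2,3-dimethoxycyclobut-2-en-1-one (two molecules)
Product: 25 (3R,4R)-3,4-bis(3-hydroxy-4,5-dimethoxybenzyl)dihydrofuran-2(3H)-one, via bis(4-alkenylcyclobutenone) 22 (not isolated), via bis(dienylketene) 23 (not isolated), via bis(cyclohexa-2,4-dienone) 24 (not isolated)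
Conditions: Pd2(dba)3 (5 mol %), P(2-furyl)3 (20 mol %), 21 (3 equiv, in two portions), dioxane (0.02 M), 50 °C until both C–Sn bonds are consumed; then 100 °C
Reagents that add atoms: none
Why: Oxidative addition of the allylic C4–Cl bond of 21 to zerovalent palladium gives an η3-oxocyclobutenylpalladium chloride, each alkenyl carbon of 18 passes from tin to palladium, and reductive elimination at the CH terminus forms the aryl C1–C2 bond of 22 at 50 °C; at 100 °C each four-membered ring opens by a conrotatory four-electron process to 23, whose ketene carbon bonds to the terminal CH2 (aryl C5–C6 bond) to give 24, and enolisation delivers the phenol. The closest known reaction type is the Stille coupling of 4-chlorocyclobutenones with alkenylstannanes under palladium/tri(2-furyl)phosphine catalysis followed by thermal ring expansion to phenols, used here twice on one substrate. Each of the two benzene rings is closed by a disrotatory six-electron electrocyclisation of the dienylketene that has its vinyl group on the ketene side, and since ring opening is reversible the unproductive outward isomer is recycled through 22. No stereocentre is formed: the C4 centres of 21 and 22 disappear on aromatisation, and lactone C3 and C4 lie one CH2 away from every reacting atom in a neutral medium. The selectivity required is regiochemical, because the η3 intermediate could also couple at its methoxy-bearing C2 terminus and would then lead to an isomeric phenol; the unsubstituted, less hindered C4 terminus and the retained MeO–C=C–C=O conjugation of the product favour the desired bond. Pd2(dba)3 avoids sacrificing stannane to reduce a divalent palladium salt, and holding at 50 °C until tin is consumed keeps acidic phenols away from unreacted stannane.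

Step 13
Reactants: 25 (3R,4R)-3,4-bis(3-hydroxy-4,5-dimethoxybenzyl)dihydrofuran-2(3H)-one
Product: 26 (−)-cubebininolide, (3R,4R)-3,4-bis(3,4,5-trimethoxybenzyl)dihydrofuran-2(3H)-one
Conditions: MeI (6 equiv), K2CO3 (4 equiv), acetone, reflux
Reagents that add atoms: iodomethane, CI
Why: Williamson ether synthesis on both phenoxides, with a base too weak to open the lactone in acetone and with any reversible enolisation at C3 returning the more stable trans isomer.

Compound list
1 | diethyl malonate | CCOC(=O)CC(=O)OCC | starting material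
2 | 2,3-dibromopropene | C=C(Br)CBr | starting material
3 | diethyl 2-(2-bromoprop-2-en-1-yl)malonate | CCOC(=O)C(CC(Br)=C)C(=O)OCC | intermediate
4 | 2-(2-bromoallyl)malonic acid | OC(=O)C(CC(Br)=C)C(=O)O | intermediate
5 | 4-bromopent-4-enoic acid | OC(=O)CCC(Br)=C | intermediate
6 | (S)-4-isopropyloxazolidin-2-one | CC(C)[C@H]1COC(=O)N1 | starting material
7 | 4-bromopent-4-enoic pivalic anhydride | CC(C)(C)C(=O)OC(=O)CCC(Br)=C | intermediate
8 | (S)-3-(4-bromopent-4-enoyl)-4-isopropyloxazolidin-2-one | CC(C)[C@H]1COC(=O)N1C(=O)CCC(Br)=C | intermediate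
9 | lithium (Z)-enolate of 8 | [Li+].[O-]/C(=C\CC(Br)=C)N1C(=O)OC[C@@H]1C(C)C | intermediate
10 | (2R,3R)-2,3-bis(2-bromoallyl)-1,4-bis[(4S)-4-isopropyl-2-oxooxazolidin-3-yl]butane-1,4-dione | CC(C)[C@H]1COC(=O)N1C(=O)[C@H](CC(Br)=C)[C@@H](CC(Br)=C)C(=O)N1C(=O)OC[C@@H]1C(C)C | intermediate
11 | (2R,3R)-2,3-bis(2-bromoallyl)butane-1,4-diol | OC[C@H](CC(Br)=C)[C@@H](CC(Br)=C)CO | intermediate
12 | (2R,3R)-2,3-bis(2-bromoallyl)-1,4-bis(tert-butyldimethylsilyloxy)butane | CC(C)(C)[Si](C)(C)OC[C@H](CC(Br)=C)[C@@H](CC(Br)=C)CO[Si](C)(C)C(C)(C)C | intermediate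
13 | (2R,3R)-1,4-bis(tert-butyldimethylsilyloxy)-2,3-bis(2-lithioallyl)butane | CC(C)(C)[Si](C)(C)OC[C@H](CC([Li])=C)[C@@H](CC([Li])=C)CO[Si](C)(C)C(C)(C)C | intermediate
14 | (2R,3R)-1,4-bis(tert-butyldimethylsilyloxy)-2,3-bis[2-(tributylstannyl)allyl]butane | CC(C)(C)[Si](C)(C)OC[C@H](CC(=C)[Sn](CCCC)(CCCC)CCCC)[C@@H](CC(=C)[Sn](CCCC)(CCCC)CCCC)CO[Si](C)(C)C(C)(C)C | intermediate
15 | (2R,3R)-2,3-bis[2-(tributylstannyl)allyl]butane-1,4-diol | OC[C@H](CC(=C)[Sn](CCCC)(CCCC)CCCC)[C@@H](CC(=C)[Sn](CCCC)(CCCC)CCCC)CO | intermediate
16 | (2R,3R)-4-hydroxy-2,3-bis[2-(tributylstannyl)allyl]butanal | O=C[C@H](CC(=C)[Sn](CCCC)(CCCC)CCCC)[C@@H](CC(=C)[Sn](CCCC)(CCCC)CCCC)CO | intermediate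
17 | (3R,4R)-3,4-bis[2-(tributylstannyl)allyl]tetrahydrofuran-2-ol (anomeric mixture) | C=C(C[C@H]1COC(O)[C@@H]1CC(=C)[Sn](CCCC)(CCCC)CCCC)[Sn](CCCC)(CCCC)CCCC | intermediate
18 | (3R,4R)-3,4-bis[2-(tributylstannyl)allyl]dihydrofuran-2(3H)-one | C=C(C[C@H]1COC(=O)[C@@H]1CC(=C)[Sn](CCCC)(CCCC)CCCC)[Sn](CCCC)(CCCC)CCCC | intermediate
19 | dimethyl squarate | COC1=C(OC)C(=O)C1=O | starting material
20 | 4-hydroxy-2,3-dimethoxycyclobut-2-en-1-one (racemic) | COC1=C(OC)C(O)C1=O | intermediate
21 | 4-chloro-2,3-dimethoxycyclobut-2-en-1-one (racemic) | COC1=C(OC)C(Cl)C1=O | intermediate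
22 | (3R,4R)-3,4-bis[2-(2,3-dimethoxy-4-oxocyclobut-2-en-1-yl)allyl]dihydrofuran-2(3H)-one (mixture at the cyclobutenone CH) | C=C(C[C@H]1COC(=O)[C@@H]1CC(=C)C2C(=O)C(OC)=C2OC)C3C(=O)C(OC)=C3OC | intermediate
23 | bis(dienylketene), each arm CH2–C(=CH2)–CH=C(OMe)–C(OMe)=C=O with the vinyl group cis to the ketene carbon chain | C=C(C[C@H]1COC(=O)[C@@H]1CC(=C)/C=C(OC)\C(OC)=C=O)/C=C(OC)\C(OC)=C=O | intermediate
24 | (3R,4R)-3,4-bis[(3,4-dimethoxy-5-oxocyclohexa-1,3-dien-1-yl)methyl]dihydrofuran-2(3H)-one | O=C1CC(C[C@H]2COC(=O)[C@@H]2CC3=CC(OC)=C(OC)C(=O)C3)=CC(OC)=C1OC | intermediate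
25 | (3R,4R)-3,4-bis(3-hydroxy-4,5-dimethoxybenzyl)dihydrofuran-2(3H)-one | COc1cc(C[C@H]2COC(=O)[C@@H]2Cc2cc(O)c(OC)c(OC)c2)cc(O)c1OC | intermediate
26 | (−)-cubebininolide, (3R,4R)-3,4-bis(3,4,5-trimethoxybenzyl)dihydrofuran-2(3H)-one | COc1cc(C[C@H]2COC(=O)[C@@H]2Cc2cc(OC)c(OC)c(OC)c2)cc(OC)c1OC | target

Total step count: 13
Longest linear sequence: 11 steps (steps 1–9, 12, 13). Steps 10 and 11 form the short second branch.

Steps most likely to fail

1. Step 12.
- What may go wrong: tin-to-palladium transfer from the hindered 1,1-disubstituted alkenylstannanes may be slow, so the chloride decays thermally before it couples. Bond formation may occur at the methoxy-bearing terminus of the η3 intermediate. The second C–Sn bond may be protonolysed once the first phenol has formed.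
- Fallback: it gives up ring construction in favour of the established oxidative-dimerisation entry to dibenzylbutyrolactones, sets out from 6 and comes back at 26. Commercial 3-(3,4,5-trimethoxyphenyl)propanoic acid is attached to 6 under the conditions of step 3 to give (S)-4-isopropyl-3-[3-(3,4,5-trimethoxyphenyl)propanoyl]oxazolidin-2-one F1. Enolisation with LiN(iPr)2 and oxidation with TiCl4 as in step 4 should give (2R,3R)-1,4-bis[(4S)-4-isopropyl-2-oxooxazolidin-3-yl]-2,3-bis(3,4,5-trimethoxybenzyl)butane-1,4-dione F2. LiBH4 reduction gives (2R,3R)-2,3-bis(3,4,5-trimethoxybenzyl)butane-1,4-diol F3, and Pr4N[RuO4]/NMO oxidation of this C2-symmetric diol gives 26 directly.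

2. Step 11.
- What may go wrong: the activated C4 position may ionise with help from the C2 methoxy group, followed by O-demethylation by chloride, during chlorination, concentration or the first minutes of the coupling.
- Fallback: it replaces the halide by an ester leaving group without a nucleophilic counter-ion, sets out from 20 and comes back at 22. Acetylation (Ac2O, pyridine, catalytic DMAP, CH2Cl2, 0 °C) gives 2,3-dimethoxy-4-oxocyclobut-2-en-1-yl acetate F4, which can be purified and stored. It is joined to 18 by the Stille coupling of allylic acetates (Pd2(dba)3, P(2-furyl)3, LiCl, DMF, rt to 50 °C) to give 22, which is then heated as in step 12.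

3. Step 4.
- What may go wrong: facial discrimination may be weak in the radical-type C–C bond formation, and the enolate may be chlorinated or protonated instead, which would lower the share of the R,R dimer.
- Fallback: it builds the two stereocentres one after the other, sets out from 8 and comes back at 11. Evans alkylation of 8 (NaN(SiMe3)2, THF, −78 °C; tert-butyl bromoacetate) gives tert-butyl (3S)-5-bromo-3-{[(4S)-4-isopropyl-2-oxooxazolidin-3-yl]carbonyl}hex-5-enoate F5. Selective imide reduction with LiBH4 gives tert-butyl (3S)-5-bromo-3-(hydroxymethyl)hex-5-enoate F6. CF3CO2H in CH2Cl2 closes it to (S)-4-(2-bromoallyl)dihydrofuran-2(3H)-one F7. Enolisation with LiN(SiMe3)2 and alkylation with 2 anti to the C4 substituent gives (3R,4R)-3,4-bis(2-bromoallyl)dihydrofuran-2(3H)-one F8, and LiBH4 reduces F8 to 11.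

Further compounds
F1 | step 12 | (S)-4-isopropyl-3-[3-(3,4,5-trimethoxyphenyl)propanoyl]oxazolidin-2-one | CC(C)[C@H]1COC(=O)N1C(=O)CCc2cc(OC)c(OC)c(OC)c2
F2 | step 12 | (2R,3R)-1,4-bis[(4S)-4-isopropyl-2-oxooxazolidin-3-yl]-2,3-bis(3,4,5-trimethoxybenzyl)butane-1,4-dione | CC(C)[C@H]1COC(=O)N1C(=O)[C@H](Cc2cc(OC)c(OC)c(OC)c2)[C@@H](Cc2cc(OC)c(OC)c(OC)c2)C(=O)N1C(=O)OC[C@@H]1C(C)C
F3 | step 12 | (2R,3R)-2,3-bis(3,4,5-trimethoxybenzyl)butane-1,4-diol | OC[C@H](Cc1cc(OC)c(OC)c(OC)c1)[C@@H](Cc1cc(OC)c(OC)c(OC)c1)CO
F4 | step 11 | 2,3-dimethoxy-4-oxocyclobut-2-en-1-yl acetate (racemic) | COC1=C(OC)C(OC(C)=O)C1=O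
F5 | step 4 | tert-butyl (3S)-5-bromo-3-{[(4S)-4-isopropyl-2-oxooxazolidin-3-yl]carbonyl}hex-5-enoate | CC(C)[C@H]1COC(=O)N1C(=O)[C@H](CC(Br)=C)CC(=O)OC(C)(C)C
F6 | step 4 | tert-butyl (3S)-5-bromo-3-(hydroxymethyl)hex-5-enoate | OC[C@H](CC(Br)=C)CC(=O)OC(C)(C)C
F7 | step 4 | (S)-4-(2-bromoallyl)dihydrofuran-2(3H)-one | C=C(Br)C[C@H]1COC(=O)C1
F8 | step 4 | (3R,4R)-3,4-bis(2-bromoallyl)dihydrofuran-2(3H)-one | C=C(Br)C[C@H]1COC(=O)[C@@H]1CC(Br)=C
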